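**Plan**
- Retrosynthesis: remove the C3 hydroxyl (enol ether oxidation), cut C3=C4 of ring C (ring-closing metathesis), cut O1–C2 (allylic etherification), then cut the two aryl–prenyl bonds.
- Enabling feature: the C4 ketone and its alpha carbon C3 in ring C are the hydrolysed and oxidised form of a C3=C4 silyl enol ether. This is an endocyclic alkene in a six-membered ring whose other atoms (C4a and C8a of ring A, O1, C2) are already joined in an aryl 1-arylallyl ether of a 2-acylphenol.
- Forward: ring A ketone 6 and ring B cinnamyl carbonate 13 are made separately and joined at O1–C2. Ring C is then closed by metathesis, C3 is hydroxylated and the acetals are removed.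
- Stereochemistry: C2 comes from the chiral iridium–phosphoramidite catalyst in step 10. C3 comes from attack of the oxidant on the enol ether face anti to the C2 aryl group in step 13.

Key step: step 12

Assumption: the (Sa,Sc,Sc) enantiomer of the binaphthol-derived N,N-bis(1-phenylethyl)phosphoramidite is taken to give the (S)-configured branched ether from a heteroatom nucleophile and a cinnamyl carbonate. If the sense proves opposite, the mirror-image ligand is used.

**Route**

Step 1
Reactants: 1 2,4-dihydroxyacetophenone; 2 3-chloro-3-methylbut-1-yne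
Product: 3 1-[2-hydroxy-4-(2-methylbut-3-yn-2-yloxy)phenyl]ethanone
Conditions: K2CO3, KI, CuI (cat.), acetone, reflux
Reagents that add atoms: none
Why: Williamson-type O-propargylation occurs only at the 4-hydroxyl because the 2-hydroxyl is tied up in the hydrogen-bonded chelate with the acetyl group.

Step 2
Reactants: 3 1-[2-hydroxy-4-(2-methylbut-3-yn-2-yloxy)phenyl]ethanone
Product: 4 1-[2-hydroxy-4-(2-methylbut-3-en-2-yloxy)phenyl]ethanone
Conditions: H2 (1 atm), Pd/CaCO3 poisoned with Pb(OAc)2, quinoline, EtOAc, rt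
Reagents that add atoms: none
Why: Semi-hydrogenation of the terminal alkyne over poisoned palladium stops at the alkene and leaves the aryl ketone untouched.

Step 3
Reactants: 4 1-[2-hydroxy-4-(2-methylbut-3-en-2-yloxy)phenyl]ethanone
Product: 5 1-[2,4-dihydroxy-3-(3-methylbut-2-en-1-yl)phenyl]ethanone
Conditions: N,N-diethylaniline, 180 °C
Reagents that add atoms: none
Why: Aromatic Claisen rearrangement of the 1,1-dimethylallyl ether delivers a prenyl group to C3, because the chelated 2-hydroxyacetophenone has the higher double-bond character in its C3–C4 bond.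

Step 4
Reactants: 5 1-[2,4-dihydroxy-3-(3-methylbut-2-en-1-yl)phenyl]ethanone
Product: 6 1-[2-hydroxy-4-(methoxymethoxy)-3-(3-methylbut-2-en-1-yl)phenyl]ethanone
Conditions: MOMCl (1.1 equiv), i-Pr2NEt, CH2Cl2, 0 °C to rt
Reagents that add atoms: chloromethyl methyl ether, COCCl
Why: Selective acetal protection (O-alkylation) of the free 4-hydroxyl, while the chelated and flanked 2-hydroxyl stays free as the later nucleophile.

Step 5
Reactants: 7 4-hydroxybenzaldehyde; 8 prenyl bromide
Product: 9 4-hydroxy-3-(3-methylbut-2-en-1-yl)benzaldehyde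
Conditions: KOH, H2O, rt (phenol in excess)
Reagents that add atoms: none
Why: C-alkylation of the phenoxide in water, where solvation of the oxygen steers the allylic bromide to the ortho carbon; both ortho positions are equivalent and para is blocked.

Step 6
Reactants: 9 4-hydroxy-3-(3-methylbut-2-en-1-yl)benzaldehyde
Product: 10 4-(methoxymethoxy)-3-(3-methylbut-2-en-1-yl)benzaldehyde
Conditions: MOMCl, i-Pr2NEt, CH2Cl2, 0 °C to rt
Reagents that add atoms: chloromethyl methyl ether, COCCl
Why: Standard MOM protection of a phenol, needed so that only the ring A phenol is nucleophilic in step 10.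

Step 7
Reactants: 10 4-(methoxymethoxy)-3-(3-methylbut-2-en-1-yl)benzaldehyde
Product: 11 ethyl (E)-3-[4-(methoxymethoxy)-3-(3-methylbut-2-en-1-yl)phenyl]prop-2-enoate
Conditions: Ph3P=CHCO2Et, toluene, 80 °C
Reagents that add atoms: ethyl (triphenylphosphoranylidene)acetate, CCOC(=O)C=P(c1ccccc1)(c1ccccc1)c1ccccc1
Why: Wittig reaction of a stabilised ylide with an aryl aldehyde gives the (E)-cinnamate.

Step 8
Reactants: 11 ethyl (E)-3-[4-(methoxymethoxy)-3-(3-methylbut-2-en-1-yl)phenyl]prop-2-enoate
Product: 12 (E)-3-[4-(methoxymethoxy)-3-(3-methylbut-2-en-1-yl)phenyl]prop-2-en-1-ol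
Conditions: i-Bu2AlH (2.2 equiv), CH2Cl2, −78 °C
Reagents that add atoms: none
Why: 1,2-Reduction of the conjugated ester by the aluminium hydride gives the allylic alcohol without touching the alkenes or the acetal.

Step 9
Reactants: 12 (E)-3-[4-(methoxymethoxy)-3-(3-methylbut-2-en-1-yl)phenyl]prop-2-en-1-ol
Product: 13 (E)-3-[4-(methoxymethoxy)-3-(3-methylbut-2-en-1-yl)phenyl]prop-2-en-1-yl methyl carbonate
Conditions: ClCO2Me, pyridine, CH2Cl2, 0 °C
Reagents that add atoms: methyl chloroformate, COC(=O)Cl
Why: Acylation of the primary alcohol gives the linear carbonate, the usual electrophile for iridium-catalysed allylic substitution.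

Step 10
Reactants: 6 1-[2-hydroxy-4-(methoxymethoxy)-3-(3-methylbut-2-en-1-yl)phenyl]ethanone; 13 (E)-3-[4-(methoxymethoxy)-3-(3-methylbut-2-en-1-yl)phenyl]prop-2-en-1-yl methyl carbonate
Product: 14 1-[2-{[(1S)-1-[4-(methoxymethoxy)-3-(3-methylbut-2-en-1-yl)phenyl]prop-2-en-1-yl]oxy}-4-(methoxymethoxy)-3-(3-methylbut-2-en-1-yl)phenyl]ethanone
Conditions: [Ir(cod)Cl]2 (2 mol%), (Sa,Sc,Sc)-phosphoramidite (4 mol%), n-PrNH2 pre-activation; K3PO4, THF, rt
Reagents that add atoms: none
Why: Iridium-catalysed asymmetric allylic etherification, in which the phenoxide attacks the aryl-substituted terminus of the allyl–iridium complex of the cyclometalated phosphoramidite catalyst, gives the branched ether and sets C2 (S) under catalyst control.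

Step 11
Reactants: 14 the (S)-configured aryl allyl ether ketone
Product: 16 tert-butyl{[1-(2-{[(1S)-1-[4-(methoxymethoxy)-3-(3-methylbut-2-en-1-yl)phenyl]prop-2-en-1-yl]oxy}-4-(methoxymethoxy)-3-(3-methylbut-2-en-1-yl)phenyl)ethenyl]oxy}dimethylsilane, via potassium enolate 15 (not isolated)
Conditions: KN(SiMe3)2 (1.1 equiv), THF, −78 °C; TBSCl, −78 to 0 °C; Et3N-buffered work-up
Reagents that add atoms: tert-butyldimethylsilyl chloride, CC(C)(C)[Si](C)(C)Cl
Why: Kinetic enolisation of the methyl ketone (its only enolisable position) and O-silylation of the enolate give the silyl enol ether under basic conditions, with no Lewis acid to ionise the allylic ether or the acetals.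

Step 12
Reactants: 16 the silyl enol ether carrying the (S)-1-arylallyl ether
Product: 17 (2S)-4-(tert-butyldimethylsilyloxy)-7-(methoxymethoxy)-2-[4-(methoxymethoxy)-3-(3-methylbut-2-en-1-yl)phenyl]-8-(3-methylbut-2-en-1-yl)-2H-chromene
Conditions: second-generation Grubbs catalyst RuCl2(=CHPh)(PCy3)(H2IMes) (5–10 mol%), degassed toluene, 60 °C, argon sparge, shielded from light
Reagents that add atoms: none
Why: The ruthenium benzylidene first exchanges with the monosubstituted vinyl group of the allylic ether, the resulting alkylidene adds across the 1,1-disubstituted silyl enol ether in an intramolecular [2+2] cycloaddition, and cycloreversion of the ruthenacyclobutane gives the endocyclic C3=C4 bond and Ru=CH2, which carries the chain with loss of ethylene. The closest known reaction type is ring-closing metathesis of acyclic silyl enol ethers to cyclic silyl enol ethers with ruthenium alkylidenes, together with the closure of 2-vinylphenyl allyl ethers to 2H-chromenes. Ring C is closed as a six-membered ring by olefin metathesis between the enol ether methylene terminus and the vinyl group, with C4a, C8a, O1 and C2 held in a cisoid array by the ortho-disubstituted arene. No stereocentre is formed, and C2 from step 10 should be untouched because the conditions are neutral and no allyl-metal or ring-opened species is involved. The step needs the catalyst to engage the two terminal alkenes and not the two prenyl groups; this is secured by the much slower reaction of trisubstituted alkenes with the alkylidene and by the ease of six-membered ring closure, while loading on the vinyl group rather than on the enol ether avoids an unreactive siloxy-substituted carbene.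

Step 13
Reactants: 17 the (2S)-4-silyloxy-2H-chromene
Product: 19 (2R,3R)-3-hydroxy-7-(methoxymethoxy)-2-[4-(methoxymethoxy)-3-(3-methylbut-2-en-1-yl)phenyl]-8-(3-methylbut-2-en-1-yl)chroman-4-one, via silyloxy epoxide 18 (not isolated)
Conditions: dimethyldioxirane (1.0 equiv, acetone solution), CH2Cl2, −78 °C; then AcOH, THF–H2O, 0 °C to rt
Reagents that add atoms: dimethyldioxirane, CC1(C)OO1
Why: Rubottom oxidation, in which the electrophilic dioxirane should epoxidise the electron-rich silyl enol ether faster than the prenyl alkenes and on the face anti to the C2 aryl group, so that acid opening of the silyloxy epoxide gives the ketone with the C3 hydroxyl trans to the aryl group (3R) without any base.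

Step 14
Reactants: 19 the bis-MOM (2R,3R)-3-hydroxyflavanone
Product: 20 3-hydroxyglabrol, (2R,3R)-3,7-dihydroxy-2-[4-hydroxy-3-(3-methylbut-2-en-1-yl)phenyl]-8-(3-methylbut-2-en-1-yl)chroman-4-one
Conditions: 3 M aq. HCl, MeOH, 40 °C
Reagents that add atoms: none
Why: Acid-catalysed transacetalisation to methanol removes both aryl MOM ethers under mild conditions, which the trans-dihydroflavonol (the thermodynamically preferred diastereomer) and the prenyl groups should tolerate.

**Compound list**

1 | 2,4-dihydroxyacetophenone | CC(=O)c1ccc(O)cc1O | starting material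
2 | 3-chloro-3-methylbut-1-yne | CC(C)(Cl)C#C | starting material
3 | 1-[2-hydroxy-4-(2-methylbut-3-yn-2-yloxy)phenyl]ethanone | CC(=O)c1ccc(OC(C)(C)C#C)cc1O | intermediate
4 | 1-[2-hydroxy-4-(2-methylbut-3-en-2-yloxy)phenyl]ethanone | CC(=O)c1ccc(OC(C)(C)C=C)cc1O | intermediate
5 | 1-[2,4-dihydroxy-3-(3-methylbut-2-en-1-yl)phenyl]ethanone | CC(=O)c1ccc(O)c(CC=C(C)C)c1O | intermediate
6 | 1-[2-hydroxy-4-(methoxymethoxy)-3-(3-methylbut-2-en-1-yl)phenyl]ethanone | CC(=O)c1ccc(OCOC)c(CC=C(C)C)c1O | intermediate
7 | 4-hydroxybenzaldehyde | O=Cc1ccc(O)cc1 | starting material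
8 | prenyl bromide (1-bromo-3-methylbut-2-ene) | CC(C)=CCBr | starting material
9 | 4-hydroxy-3-(3-methylbut-2-en-1-yl)benzaldehyde | CC(C)=CCc1cc(C=O)ccc1O | intermediate
10 | 4-(methoxymethoxy)-3-(3-methylbut-2-en-1-yl)benzaldehyde | CC(C)=CCc1cc(C=O)ccc1OCOC | intermediate
11 | ethyl (E)-3-[4-(methoxymethoxy)-3-(3-methylbut-2-en-1-yl)phenyl]prop-2-enoate | CCOC(=O)/C=C/c1ccc(OCOC)c(CC=C(C)C)c1 | intermediate
12 | (E)-3-[4-(methoxymethoxy)-3-(3-methylbut-2-en-1-yl)phenyl]prop-2-en-1-ol | OC/C=C/c1ccc(OCOC)c(CC=C(C)C)c1 | intermediate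
13 | (E)-3-[4-(methoxymethoxy)-3-(3-methylbut-2-en-1-yl)phenyl]prop-2-en-1-yl methyl carbonate | COC(=O)OC/C=C/c1ccc(OCOC)c(CC=C(C)C)c1 | intermediate
14 | 1-[2-{[(1S)-1-[4-(methoxymethoxy)-3-(3-methylbut-2-en-1-yl)phenyl]prop-2-en-1-yl]oxy}-4-(methoxymethoxy)-3-(3-methylbut-2-en-1-yl)phenyl]ethanone | CC(C)=CCc1cc([C@@H](Oc2c(CC=C(C)C)c(OCOC)ccc2C(C)=O)C=C)ccc1OCOC | intermediate
15 | potassium enolate of 14 (S at the allylic ether carbon) | CC(C)=CCc1cc([C@@H](Oc2c(CC=C(C)C)c(OCOC)ccc2C(=C)[O-])C=C)ccc1OCOC.[K+] | intermediate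
16 | tert-butyldimethylsilyl enol ether of 14 (S at the allylic ether carbon) | CC(C)=CCc1cc([C@@H](Oc2c(CC=C(C)C)c(OCOC)ccc2C(=C)O[Si](C)(C)C(C)(C)C)C=C)ccc1OCOC | intermediate
17 | (2S)-4-(tert-butyldimethylsilyloxy)-7-(methoxymethoxy)-2-[4-(methoxymethoxy)-3-(3-methylbut-2-en-1-yl)phenyl]-8-(3-methylbut-2-en-1-yl)-2H-chromene | CC(C)=CCc1cc([C@H]2Oc3c(CC=C(C)C)c(OCOC)ccc3C(O[Si](C)(C)C(C)(C)C)=C2)ccc1OCOC | intermediate
18 | 3,4-epoxide of 17 (4-silyloxy oxirane cis-fused to ring C, oxygen on the face opposite the C2 aryl group, C2 as in 17) | CC(C)=CCc1cc([C@H]2Oc3c(CC=C(C)C)c(OCOC)ccc3[C@]4(O[Si](C)(C)C(C)(C)C)O[C@H]24)ccc1OCOC | intermediate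
19 | (2R,3R)-3-hydroxy-7-(methoxymethoxy)-2-[4-(methoxymethoxy)-3-(3-methylbut-2-en-1-yl)phenyl]-8-(3-methylbut-2-en-1-yl)chroman-4-one | CC(C)=CCc1cc([C@H]2Oc3c(CC=C(C)C)c(OCOC)ccc3C(=O)[C@@H]2O)ccc1OCOC | intermediate
20 | 3-hydroxyglabrol, (2R,3R)-3,7-dihydroxy-2-[4-hydroxy-3-(3-methylbut-2-en-1-yl)phenyl]-8-(3-methylbut-2-en-1-yl)chroman-4-one | CC(C)=CCc1cc([C@H]2Oc3c(ccc(O)c3CC=C(C)C)C(=O)[C@@H]2O)ccc1O | target

**Step count**
Total: 14 steps. Longest linear sequence: 10 steps (steps 5 to 14, from 4-hydroxybenzaldehyde).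

**Steps most likely to fail**

1. Step 10. The phenoxide of 6 is chelated to the acetyl group and flanked on both sides, so attack on the allyl–iridium complex may be slow. The electron-rich branched ether may also re-ionise on the catalyst, which would erode the branched selectivity and the enantiomeric purity.
Fallback, setting out from 10 and returning at 14: stereospecific rather than enantioselective substitution. Aldehyde 10 would be treated with CH2=CHMgBr in THF to give racemic 1-[4-(methoxymethoxy)-3-(3-methylbut-2-en-1-yl)phenyl]prop-2-en-1-ol F1. Kinetic resolution with Candida antarctica lipase B and vinyl acetate should acetylate the (R)-enantiomer and leave (1S)-1-[4-(methoxymethoxy)-3-(3-methylbut-2-en-1-yl)phenyl]prop-2-en-1-ol F2, which is separated from the (1R)-acetate F3. Alcohol F2 would be converted with ClCO2Me and pyridine into the branched (1S)-methyl carbonate F4. The sodium phenoxide of 6 (from NaN(SiMe3)2) would then displace the carbonate under RhCl(PPh3)3 modified with P(OMe)3. This rhodium-catalysed allylic etherification is branched-selective and proceeds with net retention, so it should give 14.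

2. Step 12. The hindered, electron-rich 1,1-disubstituted enol ether may cyclise slowly. The catalyst could then decompose, isomerise the allylic ether through ruthenium hydrides, or the enol ether could hydrolyse before ring closure.
Fallback, setting out from 6 and 10 and returning at 20: ring C is closed at O1–C2 instead of C3=C4. Phenol 6 would be protected (NaH, MOMCl, DMF) as 1-[2,4-bis(methoxymethoxy)-3-(3-methylbut-2-en-1-yl)phenyl]ethanone F5. Claisen–Schmidt condensation with 10 (KOH, EtOH) would give the (E)-chalcone F6. Juliá–Colonna epoxidation (poly-L-leucine, urea–H2O2, DBU, THF) is nucleophilic, so it should touch only the enone and give the (2R,3S)-chalcone epoxide F7. HCl in MeOH would then remove the three acetals and let the liberated ring A phenol open the epoxide at the benzylic carbon, which gives the trans-dihydroflavonol 20 directly.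

3. Step 13. The dioxirane may also epoxidise a prenyl alkene, or may attack the enol ether with incomplete facial selectivity.
Fallback, setting out from 17 and returning at 19: enolate hydroxylation in place of enol ether epoxidation. Mild hydrolysis of 17 (AcOH, THF–H2O) would give (2S)-7-(methoxymethoxy)-2-[4-(methoxymethoxy)-3-(3-methylbut-2-en-1-yl)phenyl]-8-(3-methylbut-2-en-1-yl)chroman-4-one F8. Its lithium enolate (LiN(SiMe3)2, THF, −78 °C, kept cold to suppress retro-oxa-Michael opening) would be hydroxylated with 2-(phenylsulfonyl)-3-phenyloxaziridine, a reagent that leaves isolated trisubstituted alkenes alone. Attack anti to the C2 aryl group should give 19.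

**Further compounds**

F1 | step 10 | racemic 1-[4-(methoxymethoxy)-3-(3-methylbut-2-en-1-yl)phenyl]prop-2-en-1-ol | C=CC(O)c1ccc(OCOC)c(CC=C(C)C)c1
F2 | step 10 | (1S)-1-[4-(methoxymethoxy)-3-(3-methylbut-2-en-1-yl)phenyl]prop-2-en-1-ol | CC(C)=CCc1cc([C@@H](O)C=C)ccc1OCOC
F3 | step 10 | (1R)-1-[4-(methoxymethoxy)-3-(3-methylbut-2-en-1-yl)phenyl]prop-2-en-1-yl acetate | CC(C)=CCc1cc([C@H](OC(C)=O)C=C)ccc1OCOC
F4 | step 10 | (1S)-1-[4-(methoxymethoxy)-3-(3-methylbut-2-en-1-yl)phenyl]prop-2-en-1-yl methyl carbonate | CC(C)=CCc1cc([C@@H](OC(=O)OC)C=C)ccc1OCOC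
F5 | step 12 | 1-[2,4-bis(methoxymethoxy)-3-(3-methylbut-2-en-1-yl)phenyl]ethanone | CC(=O)c1ccc(OCOC)c(CC=C(C)C)c1OCOC
F6 | step 12 | (E)-1-[2,4-bis(methoxymethoxy)-3-(3-methylbut-2-en-1-yl)phenyl]-3-[4-(methoxymethoxy)-3-(3-methylbut-2-en-1-yl)phenyl]prop-2-en-1-one | CC(C)=CCc1cc(/C=C/C(=O)c2ccc(OCOC)c(CC=C(C)C)c2OCOC)ccc1OCOC
F7 | step 12 | (2R,3S)-2,3-epoxy-1-[2,4-bis(methoxymethoxy)-3-(3-methylbut-2-en-1-yl)phenyl]-3-[4-(methoxymethoxy)-3-(3-methylbut-2-en-1-yl)phenyl]propan-1-one | CC(C)=CCc1cc([C@@H]2O[C@H]2C(=O)c3ccc(OCOC)c(CC=C(C)C)c3OCOC)ccc1OCOC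
F8 | step 13 | (2S)-7-(methoxymethoxy)-2-[4-(methoxymethoxy)-3-(3-methylbut-2-en-1-yl)phenyl]-8-(3-methylbut-2-en-1-yl)chroman-4-one | CC(C)=CCc1cc([C@H]2Oc3c(CC=C(C)C)c(OCOC)ccc3C(=O)C2)ccc1OCOC
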